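**Retrosynthetic overview**
1. Target ⇒ jaeschkeanadiol: the C-6 ester C–O bond and both oxirane C–O bonds are made last, in one operation, with bis(4-methoxybenzoyl) peroxide (acyl transfer to the alkoxide, then α-face epoxidation by the peracid this releases).
2. Jaeschkeanadiol ⇒ trans-fused hydroxy-hydroazulenone + isopropyl Grignard reagent (C-4 carbinol).
3. Hydroazulenone ⇒ ring-closing metathesis (C-8=C-9) of a cyclopentanone carrying an allyl arm on C-1 and a methallyl carbinol arm on C-5.
4. That cyclopentanone ⇒ one-pot copper-catalysed asymmetric conjugate methylation of 3-allylcyclopent-2-enone and aldol with 3-methylbut-3-enal (C-1, C-5, C-6).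
5. Ring order: five-membered ring from the commercial enone, then the seven-membered ring, then the oxirane.

Assumption: C-1 to C-10 are daucane locants (C-1 angular-methyl carbon, C-4 isopropyl carbinol, C-5 ring-fusion CH, C-6 ester carbon, C-8/C-9 oxirane carbons; α = face of H-5), and the phosphoramidite enantiomer in step 3 is chosen to give the R quaternary centre.

**Step 1**
Reactants: 1 3-ethoxycyclopent-2-en-1-one; 2 allylmagnesium bromide
Product: 4 3-(prop-2-en-1-yl)cyclopent-2-en-1-one, via carbinol adduct 3 (not isolated)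
Conditions: 2 (1.2 equiv), THF, 0 °C; then 1 M HCl, 0 °C, 30 min
Reagents that add atoms: allylmagnesium bromide, C=CC[Mg]Br; water, O
Why: Stork–Danheiser enone transposition (1,2-addition to the vinylogous ester, then acid hydrolysis of the enol ether and loss of water); brief cold acid keeps the allyl double bond out of conjugation, and no stereocentre is formed.

**Step 2**
Reactants: 5 3-methylbut-3-en-1-ol
Product: 6 3-methylbut-3-enal
Conditions: Dess–Martin periodinane (1.1 equiv), pyridine (3 equiv), CH2Cl2, 0 °C; cold aq. NaHCO3–Na2S2O3 wash, dried (MgSO4), used at once as a CH2Cl2 solution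
Reagents that add atoms: none
Why: Buffered Dess–Martin oxidation gives the β,γ-unsaturated aldehyde without shifting the double bond into conjugation; no stereocentre.

**Step 3**
Reactants: 4 3-(prop-2-en-1-yl)cyclopent-2-en-1-one; 7 trimethylaluminium; 6 3-methylbut-3-enal
Product: 9 (2S,3R)-2-[(1S)-1-hydroxy-3-methylbut-3-en-1-yl]-3-methyl-3-(prop-2-en-1-yl)cyclopentan-1-one, via aluminium enolate 8 (not isolated)
Conditions: Me3Al (1.3 equiv), CuTC [copper thiophene-2-carboxylate, Cu(O2CC4H3S)] (5 mol %), BINOL-derived N,N-bis(1-phenylethyl)phosphoramidite (10 mol %; the unlike BINOL/amine diastereomer, as the enantiomer that gives the R enolate), Et2O, −30 °C; then 6 (2 equiv, dried CH2Cl2 solution), −78 °C; aq. potassium sodium tartrate (KNaC4H4O6)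
Reagents that add atoms: trimethylaluminium, C[Al](C)C
Why: Copper-catalysed asymmetric conjugate addition puts methyl on one face of the β-carbon and sets the quaternary centre (R), and the regiodefined aluminium enolate then adds to the aldehyde through a Zimmerman–Traxler chair (cyclic E-enolate gives the anti aldol) on the ring face syn to methyl and anti to the larger allyl arm, setting C-2 (S) and C-1' (S); I expect only moderate selectivity here (roughly 4:1 at the ring carbon and 5:1 anti:syn, an estimate), so minor isomers are removed by chromatography.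

**Step 4**
Reactants: 9 (2S,3R)-2-[(1S)-1-hydroxy-3-methylbut-3-en-1-yl]-3-methyl-3-(prop-2-en-1-yl)cyclopentan-1-one
Product: 10 (3aR,8S,8aS)-8-hydroxy-3a,6-dimethyl-3,3a,4,7,8,8a-hexahydroazulen-1(2H)-one
Conditions: second-generation Grubbs catalyst RuCl2(=CHPh)(H2IMes)(PCy3) (5 mol %), CH2Cl2 (5 mM), 40 °C
Reagents that add atoms: none
Why: Ring-closing metathesis between the monosubstituted and the 1,1-disubstituted alkene closes the seven-membered ring with its trisubstituted alkene and loses ethene; the two arms are trans on the cyclopentanone, so the ring fusion is trans and no stereocentre is touched.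

**Step 5**
Reactants: 10 (3aR,8S,8aS)-8-hydroxy-3a,6-dimethyl-3,3a,4,7,8,8a-hexahydroazulen-1(2H)-one; 11 isopropylmagnesium chloride
Product: 12 jaeschkeanadiol [(3R,3aS,4S,8aR)-6,8a-dimethyl-3-(propan-2-yl)-1,2,3,3a,4,5,8,8a-octahydroazulene-3,4-diol]
Conditions: i-PrMgCl (3 equiv), LaCl3·2LiCl (30 mol %), THF, 0 °C; aq. NH4Cl
Reagents that add atoms: isopropylmagnesium chloride, CC(C)[Mg]Cl
Why: Lanthanum-promoted Grignard 1,2-addition (suppresses enolisation and β-hydride reduction); isopropyl enters from the α-face, anti to the C-6 ring bond on the neighbouring ring-fusion carbon and anti to the angular methyl, which sets C-4 (R, hydroxyl cis to the angular methyl).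

**Step 6**
Reactants: 13 4-methoxybenzoic anhydride; 14 hydrogen peroxide
Product: 15 bis(4-methoxybenzoyl) peroxide
Conditions: 13 (2.1 equiv), 30% aq. H2O2 (1.0 equiv), NaOH (2.0 equiv, added over 1 h), THF–H2O, 0 °C; diluted with ice water, solid filtered off and washed with cold water; kept cold and used within a day
Reagents that add atoms: hydrogen peroxide, OO
Why: Acyl transfer from the anhydride to hydroperoxide anion gives the peroxycarboxylate, which is acylated by a second anhydride molecule (the anhydride variant of the classical diacyl peroxide synthesis, as used for diacetyl peroxide); each anhydride molecule gives up one acyl group and the other leaves as sodium 4-methoxybenzoate, and no stereocentre is formed.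

**Step 7**
Reactants: 12 jaeschkeanadiol; 15 bis(4-methoxybenzoyl) peroxide
Product: 18 (3R,3aS,4S,6R,7S,8aR)-6,7-epoxy-3-hydroxy-6,8a-dimethyl-3-(propan-2-yl)decahydroazulen-4-yl 4-methoxybenzoate (8α,9α-epoxyjaeschkeanadiol 6-O-p-methoxybenzoate), via anisate ester 16 (not isolated), via 4-methoxyperoxybenzoic acid 17 (not isolated)
Conditions: NaH (1.05 equiv), THF, 0 °C; 15 (1.1 equiv), −20 °C; then AcOH (1.1 equiv), CH2Cl2, 0 °C → rt
Reagents that add atoms: bis(4-methoxybenzoyl) peroxide, COc1ccc(cc1)C(=O)OOC(=O)c1ccc(OC)cc1
Why: Proposed new method: acylative epoxidation with a diaroyl peroxide – the sodium alkoxide of the less hindered secondary hydroxyl attacks one acyl carbon of the peroxide (hard O-nucleophile, addition–elimination), forming the C-6 ester C–O bond and expelling 4-methoxyperoxybenzoate; after protonation this one equivalent of peracid epoxidises the only alkene (Prilezhaev, concerted) from the α-face, anti to the axial angular methyl at C-1 that shields the β-face, setting C-8 (R) and C-9 (S); the closest known reaction type is the cleavage of dibenzoyl peroxide by sodium methoxide into methyl benzoate and sodium perbenzoate (the classical preparation of perbenzoic acid) followed by peracid epoxidation, and what is new is a substrate alkoxide as the nucleophile with the released peracid used on the same molecule.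

**Compound list**
1 | 3-ethoxycyclopent-2-en-1-one | CCOC1=CC(=O)CC1 | starting material
2 | allylmagnesium bromide | C=CC[Mg]Br | starting material
3 | 3-ethoxy-1-(prop-2-en-1-yl)cyclopent-2-en-1-ol (racemic carbinol adduct, formed as its magnesium alkoxide) | CCOC1=CC(O)(CC=C)CC1 | intermediate
4 | 3-(prop-2-en-1-yl)cyclopent-2-en-1-one | C=CCC1=CC(=O)CC1 | intermediate
5 | 3-methylbut-3-en-1-ol | CC(=C)CCO | starting material
6 | 3-methylbut-3-enal | CC(=C)CC=O | intermediate
7 | trimethylaluminium | C[Al](C)C | starting material
8 | dimethylaluminium enolate of (R)-3-methyl-3-(prop-2-en-1-yl)cyclopentanone (enolate towards C-2) | C[C@]1(CC=C)CCC(O[Al](C)C)=C1 | intermediate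
9 | (2S,3R)-2-[(1S)-1-hydroxy-3-methylbut-3-en-1-yl]-3-methyl-3-(prop-2-en-1-yl)cyclopentan-1-one | O[C@@H](CC(C)=C)[C@@H]1[C@@](C)(CC=C)CCC1=O | intermediate
10 | (3aR,8S,8aS)-8-hydroxy-3a,6-dimethyl-3,3a,4,7,8,8a-hexahydroazulen-1(2H)-one (trans-fused) | O[C@H]1CC(C)=CC[C@@]2(C)CCC(=O)[C@H]12 | intermediate
11 | isopropylmagnesium chloride | CC(C)[Mg]Cl | starting material
12 | jaeschkeanadiol, (3R,3aS,4S,8aR)-6,8a-dimethyl-3-(propan-2-yl)-1,2,3,3a,4,5,8,8a-octahydroazulene-3,4-diol | O[C@H]1CC(C)=CC[C@@]2(C)CC[C@@](O)(C(C)C)[C@H]12 | intermediate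
13 | 4-methoxybenzoic anhydride | COc1ccc(cc1)C(=O)OC(=O)c1ccc(OC)cc1 | starting material
14 | hydrogen peroxide | OO | starting material
15 | bis(4-methoxybenzoyl) peroxide | COc1ccc(cc1)C(=O)OOC(=O)c1ccc(OC)cc1 | intermediate
16 | (3R,3aS,4S,8aR)-3-hydroxy-6,8a-dimethyl-3-(propan-2-yl)-1,2,3,3a,4,5,8,8a-octahydroazulen-4-yl 4-methoxybenzoate | COc1ccc(cc1)C(=O)O[C@H]1CC(C)=CC[C@@]2(C)CC[C@@](O)(C(C)C)[C@H]12 | intermediate
17 | 4-methoxyperoxybenzoic acid | COc1ccc(cc1)C(=O)OO | intermediate
18 | (3R,3aS,4S,6R,7S,8aR)-6,7-epoxy-3-hydroxy-6,8a-dimethyl-3-(propan-2-yl)decahydroazulen-4-yl 4-methoxybenzoate | COc1ccc(C(=O)O[C@H]2C[C@@]3(C)O[C@H]3C[C@@]3(C)CC[C@@](O)(C(C)C)[C@H]23)cc1 | target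

**Step count**
Total: 7 steps. Longest linear sequence: 5 steps (1, 3, 4, 5, 7).

**Three steps most likely to fail**

Step 3 (asymmetric conjugate addition–aldol). The ring-face selectivity rests only on methyl versus allyl, the anti:syn ratio of a cyclopentanone enolate is moderate, and about 90% ee is expected (12 can be recrystallised to raise it). Wrong-face isomers must be separated at 9 or 10. The fallback takes the carbinol configuration out of the aldol and sets it by a hydroxyl-directed reduction. It sets out from 12 as obtained from step 5, still holding the carbinol epimer (3R,3aS,4R,8aR)-6,8a-dimethyl-3-(propan-2-yl)-1,2,3,3a,4,5,8,8a-octahydroazulene-3,4-diol F1. The mixture is oxidised at the secondary hydroxyl only (Dess–Martin periodinane, pyridine, CH2Cl2, 0 °C) to the single ketol (3R,3aR,8aR)-3-hydroxy-6,8a-dimethyl-3-(propan-2-yl)-2,3,3a,5,8,8a-hexahydroazulen-4(1H)-one F2, whose trans ring fusion is kept under the buffered conditions. Without purification (the alkene is β,γ to the ketone), F2 is reduced with Me4NBH(OAc)3 in MeCN–AcOH at −30 °C (Evans–Saksena 1,3-anti reduction, hydride delivered from the β-face tertiary hydroxyl) and comes back at 12. This rescues the carbinol epimers but not the wrong-face isomers.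

Step 5 (secondary Grignard reagent on a hindered, enolisable β-hydroxy ketone). Enolisation, β-hydride reduction or retro-aldol opening may compete. The fallback brings in the three carbons as an sp2 nucleophile and reduces afterwards. It sets out from 10: isopropenylmagnesium bromide with CeCl3 in THF at −78 °C (same face of attack) gives (3S,3aS,4S,8aR)-6,8a-dimethyl-3-(prop-1-en-2-yl)-1,2,3,3a,4,5,8,8a-octahydroazulene-3,4-diol F3. Hydrogenation with RhCl(PPh3)3 under 1 atm H2 in benzene, which reduces the 1,1-disubstituted alkene much faster than the trisubstituted ring alkene, comes back at 12.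

Step 7 (the proposed acylative epoxidation). The alkoxide may attack the O–O bond instead of the acyl carbon, the electron-rich peroxide may decompose by carboxy inversion, or the face selectivity of the free peracid may be lower than expected. The fallback uses known chemistry and sets out from 12. Hydroxyl-directed epoxidation with VO(acac)2 (2 mol %) and t-BuOOH in CH2Cl2 delivers oxygen from the vanadate ester of the homoallylic C-6 hydroxyl to the α-face and gives (3R,3aS,4S,6R,7S,8aR)-6,7-epoxy-6,8a-dimethyl-3-(propan-2-yl)decahydroazulene-3,4-diol F4. Acylation of its secondary hydroxyl with 13, Et3N and DMAP in CH2Cl2 comes back at 18.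

**Further compounds**
F1 | step 3 | (3R,3aS,4R,8aR)-6,8a-dimethyl-3-(propan-2-yl)-1,2,3,3a,4,5,8,8a-octahydroazulene-3,4-diol | O[C@@H]1CC(C)=CC[C@@]2(C)CC[C@@](O)(C(C)C)[C@H]12
F2 | step 3 | (3R,3aR,8aR)-3-hydroxy-6,8a-dimethyl-3-(propan-2-yl)-2,3,3a,5,8,8a-hexahydroazulen-4(1H)-one | O=C1CC(C)=CC[C@@]2(C)CC[C@@](O)(C(C)C)[C@H]12
F3 | step 5 | (3S,3aS,4S,8aR)-6,8a-dimethyl-3-(prop-1-en-2-yl)-1,2,3,3a,4,5,8,8a-octahydroazulene-3,4-diol | O[C@H]1CC(C)=CC[C@@]2(C)CC[C@@](O)(C(C)=C)[C@H]12
F4 | step 7 | (3R,3aS,4S,6R,7S,8aR)-6,7-epoxy-6,8a-dimethyl-3-(propan-2-yl)decahydroazulene-3,4-diol | O[C@H]1C[C@@]2(C)O[C@H]2C[C@@]2(C)CC[C@@](O)(C(C)C)[C@H]12
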